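## The problem

The lactone oxygen is O1, the carbonyl carbon C2, the methyl-bearing carbon C3, the enol carbon C4 and the ylidene-bearing carbon C5. The chain runs from the exocyclic C6 to C14, which is bonded to C4 of furan A; furan B is joined through one CH2 group to C2 of furan A.

The compound is an open chain, so the task is chain building, not ring fusion. It has a (5Z)-ylidene tetronic acid head, one methyl-bearing stereocentre at C7 (S), a (9E,11E)-diene with a methyl group on C11, and a 2,4-disubstituted furan linked to a 3-substituted furan as a difurylmethane. C7 is the only stereocentre, so no other centre can direct it. It must come from a reagent, an auxiliary or a temporary stereocentre. Once the ylidene lactone is in place the C7 hydrogen is vinylogously acidic, which limits the base that may be used late.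

Three alkene geometries have to be secured: 11E (trisubstituted), 9E (disubstituted) and 5Z (exocyclic, chain cis to O1). The two furans and their shared CH2 group exclude strong acid, electrophilic oxidants and heterogeneous hydrogenation. The tetronic acid is a strong, chelating acid that would quench organometallic reagents, so it has to travel masked.

The feature that opens the route is the array C6–C7(H)(CH3)–C8H2–C9=C10. With C6 at the carboxyl level this is a 2-methylalk-4-enoic acid, the product pattern of an ester enolate Claisen rearrangement. In the precursor, C10 is a carbinol carbon flanked by a vinyl group (the future C8 and C9) and by the C11=C12 alkene.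

## Retrosynthesis

**Unmasking the head.** Target 28 is traced back to its 4-O-methyl ether 27; only the O–CH3 bond is cut. The methyl ether is the smallest mask for the tetronic acid and is also what allows C5 to be metalated earlier. The forward step must remove the methyl group by attack at carbon without touching the C5=C6 geometry, the diene or the furans.

**C5=C6.** Ether 27 is cut at the exocyclic alkene into aldehyde 21 and methyl tetronate 23, by way of aldol 25. Cutting C6–C7 instead would put the bond formation on the stereocentre itself. Cutting O1–C5 (Alternative 2) needs a longer, geometry-defined enynoic acid. The cut reduces the head to 23, one step from commercial 22, and the chain to a C6 aldehyde. The forward reactions are an aldol addition of the C5 anion 24 and an elimination through mesylate 26; they must not epimerise the α-stereocentre of 21 and must give the Z alkene.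

**Oxidation level of C6.** Aldehyde 21 is traced through alcohol 20 to acid 19. No skeletal bond is cut. The carboxyl level at C6 is what the next disconnection needs, and acid 19 can be purified by extraction.

**C7–C8, the key cut.** Acid 19 is traced, through silyl ester 18 and silyl ketene acetal 17, to propanoate 16. The C7–C8 bond is cut, the C9=C10 alkene moves back to C8=C9, and C10 regains its oxygen. An auxiliary-based enolate alkylation would make the same bond but needs a dienyl halide and extra auxiliary steps (kept as the fallback). The sigmatropic route forms the bond, the 9E alkene and the C7 centre in one operation. It exchanges a remote methyl stereocentre for a secondary carbinol next to two alkenes, which is much easier to obtain in one configuration. The forward reaction needs an E ketene acetal, a chair transition state and reaction through the vinyl group only.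

**C9–C10 and the carbinol centre.** Propanoate 16 comes from alcohol 15 by acylation. Alcohol 15 comes from racemate 14 by enzymatic resolution, and 14 from enal 12 and vinyl Grignard reagent 13. Cutting C10–C11 instead would require a stereodefined trisubstituted alkenyl metal. The forward steps are a 1,2-addition, a resolution that keeps the slow-reacting S alcohol, and an acylation under basic conditions so that the bis-allylic C–O bond is not ionised.

**C11=C12.** Enal 12 is cut at the trisubstituted alkene to aldehyde 11 and a formyl-stabilised phosphorane carrying the C11 methyl group. The reaction must give the E geometry, which a stabilised ylide does under thermodynamic control.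

**C13–C14 region.** Aldehyde 11 is traced through ester 9 and acrylate 8 to furaldehyde 7: the bond between the two chain carbons next to furan A is formed as an alkene and then saturated. This two-carbon extension uses the formyl group that 7 already carries. The conjugate reduction must spare both furans.

**Difurylmethane bond.** Aldehyde 7 is cut between the CH2 group and C2 of furan A into furan-3-carbaldehyde 3 and bromide 2, which comes from alcohol 1. The formyl group of 3 serves as the anchor of the chain and, converted in the flask to amino alkoxide 4, as the element that sends metalation to the remote α-position (5). Alkylation then gives 6 and, on hydrolysis, 7. Building furan A from acyclic material (Alternative 1) or joining the rings by cross-coupling (Alternative 3) are the neighbouring options.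

## Roads not taken

**Alternative 1:** Furan A would be cut at its C3=C4 bond. An acyclic mixed acetal A1, carrying a vinyl group and a 1,1-disubstituted alkene, would be closed by the second-generation Grubbs catalyst to a 2-methoxy-2,5-dihydrofuran. Pyridinium p-toluenesulfonate in the same pot would then aromatise it by loss of the methoxy group to give silyl ether A2.

- Merits: the 2,4-substitution pattern of furan A is fixed by construction, and the three-carbon side chain arrives at the right length.
- Weak points: A1 is a multi-step compound whose two halves are not commercial; ring closure onto a 1,1-disubstituted alkene is the slow case of metathesis; the acid needed for aromatisation acts in the presence of furan B. A2 is still two steps from aldehyde 11.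
- Comparison: this road is better in regiochemical certainty. The chosen plan sets against it two steps from commercial furans to 7 and a known directing effect. Alternative 1 also spends its key step on the tail and leaves C7 unsolved.

**Alternative 2:** The lactone would be cut at O1–C5. The carboxylic acid of enynoic acid A3 would add to the AgNO3-activated alkyne in a 5-exo-dig closure to give A4, which is the same compound as 27.

- Merits: anti addition across the alkyne sets the Z geometry stereospecifically, and neither strong base nor an elimination is needed at the head.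
- Weak points: A3 must be made from the same C6 aldehyde 21 by alkyne homologation next to the stereocentre and then joined to a β-methoxyacrylate unit whose tetrasubstituted alkene must hold the carboxyl and alkynyl groups cis. 6-endo closure to a pyranone competes. The count from 21 is clearly higher than two steps.
- Comparison: for control of the 5Z alkene this road is the better one in principle. The chosen plan sets against it the thermodynamic preference of 4-methoxy-5-ylidene butenolides for the Z isomer and a two-step head assembly from 23. This road also leaves C7 to other chemistry.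

**Alternative 3:** The difurylmethane would be cut at the same CH2–C2 bond as in the chosen plan, but formed by Suzuki coupling. Ester A5 would be borylated at the free α-position remote from the side chain to give pinacol boronate A6, and A6 would couple with bromide 2 under PdCl2(dppf) and K3PO4 to give ester A7, the ethyl analogue of 9.

- Merits: mild conditions; no long cryogenic metalation; no organolithium in the presence of the acidic difurylmethane CH2 group.
- Weak points: 2-furyl boronates are prone to protodeboronation, and benzylic-type bromides tend to homocouple. A5 itself takes two steps from 3, so A7 is reached in about as many steps as 9.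
- Comparison: in robustness of the C–C bond formation this road is as good as or better than step 2. The chosen plan sets against it one step fewer, no precious-metal catalyst, and a formyl group that serves as both directing group and chain anchor. The cross-coupling idea is kept as the fallback for step 2.

Key step: step 10

Remark: the descriptor E for ketene acetal 17 follows the sequence rule (OSi outranks OC), which means methyl trans to OSiMe3 and cis to the allylic oxygen. Compound 22 and the two phosphoranes of steps 3 and 6 are taken to be commercial.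

## Route

Step 1
Reactants: 1 furan-3-ylmethanol
Product: 2 3-(bromomethyl)furan
Conditions: PBr3, pyridine (cat.), Et2O, −10 to 0 °C; kept cold as a dried solution
Reagents that add atoms: phosphorus tribromide, BrP(Br)Br
Why: Bromination of a primary heteroarylmethyl alcohol through its phosphite ester with displacement by bromide; the bromide is used at once in solution because furylmethyl halides polymerise on concentration.

Step 2
Reactants: 3 furan-3-carbaldehyde; 2 3-(bromomethyl)furan
Product: 7 5-(furan-3-ylmethyl)furan-3-carbaldehyde, via lithium amino alkoxide 4 (not isolated), via C5-lithiated amino alkoxide 5 (not isolated), via alkylated amino alkoxide 6 (not isolated)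
Conditions: morpholine, nBuLi, THF, −78 °C; 3; sBuLi, −78 °C, several h; 2, −78 to 0 °C; H2O
Reagents that add atoms: none
Why: α-Amino alkoxide directed lithiation: the bulky, non-chelating morpholino alkoxide shields C2 and sends deprotonation to the remote α-position C5; the furyllithium is then alkylated by the reactive furylmethyl bromide and water releases the aldehyde.

Step 3
Reactants: 7 5-(furan-3-ylmethyl)furan-3-carbaldehyde
Product: 8 methyl (2E)-3-[5-(furan-3-ylmethyl)furan-3-yl]prop-2-enoate
Conditions: Ph3P=CHCO2Me, CH2Cl2, 25 °C
Reagents that add atoms: methyl (triphenylphosphoranylidene)acetate, COC(=O)C=P(c1ccccc1)(c1ccccc1)c1ccccc1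
Why: Wittig reaction of a stabilised ylide with a heteroaryl aldehyde; the E isomer should predominate, and the geometry is of no consequence because the alkene is reduced next.

Step 4
Reactants: 8 methyl (2E)-3-[5-(furan-3-ylmethyl)furan-3-yl]prop-2-enoate
Product: 9 methyl 3-[5-(furan-3-ylmethyl)furan-3-yl]propanoate
Conditions: Mg turnings, MeOH, 0 to 25 °C; aq. NH4Cl
Reagents that add atoms: none
Why: Dissolving-metal conjugate reduction of a β-heteroaryl acrylate by electron transfer from Mg; it leaves the furans untouched, and the methyl ester makes transesterification by the solvent degenerate.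

Step 5
Reactants: 9 methyl 3-[5-(furan-3-ylmethyl)furan-3-yl]propanoate
Product: 11 3-[5-(furan-3-ylmethyl)furan-3-yl]propanal, via aluminium hemiacetal 10 (not isolated)
Conditions: iBu2AlH (1 equiv), CH2Cl2, −78 °C; MeOH, then aq. KNaC4H4O6
Reagents that add atoms: none
Why: Partial reduction of an ester: the tetrahedral aluminium hemiacetal is stable at −78 °C and gives the aldehyde only on hydrolysis.

Step 6
Reactants: 11 3-[5-(furan-3-ylmethyl)furan-3-yl]propanal
Product: 12 (2E)-5-[5-(furan-3-ylmethyl)furan-3-yl]-2-methylpent-2-enal
Conditions: Ph3P=C(CH3)CHO, toluene, 90 °C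
Reagents that add atoms: 2-(triphenylphosphoranylidene)propanal, CC(C=O)=P(c1ccccc1)(c1ccccc1)c1ccccc1
Why: Wittig reaction of a formyl-stabilised ylide, which should give the E trisubstituted enal (the future 11E alkene) under thermodynamic control; the α-branched product enal is much less reactive towards the ylide than 11.

Step 7
Reactants: 12 (2E)-5-[5-(furan-3-ylmethyl)furan-3-yl]-2-methylpent-2-enal; 13 vinylmagnesium bromide
Product: 14 rac-(4E)-7-[5-(furan-3-ylmethyl)furan-3-yl]-4-methylhepta-1,4-dien-3-ol
Conditions: THF, −78 to 0 °C; sat. aq. NH4Cl
Reagents that add atoms: none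
Why: Grignard 1,2-addition to an α-branched enal forms the C9–C10 bond; the carbinol is racemic at this stage and the near-neutral quench protects the bis-allylic alcohol from ionisation.

Step 8
Reactants: 14 rac-(4E)-7-[5-(furan-3-ylmethyl)furan-3-yl]-4-methylhepta-1,4-dien-3-ol
Product: 15 (3S,4E)-7-[5-(furan-3-ylmethyl)furan-3-yl]-4-methylhepta-1,4-dien-3-ol
Conditions: immobilised Candida antarctica lipase B, vinyl acetate, tBuOMe, 30 °C, stopped slightly past half conversion; chromatography
Reagents that add atoms: none
Why: Lipase-catalysed kinetic resolution by acyl transfer: by the empirical size rule for secondary alcohols (vinyl as the medium group, the α-branched alkenyl chain as the large one) the R enantiomer should be acetylated and the S alcohol left behind; running past half conversion protects the enantiomeric purity of the recovered alcohol.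

Step 9
Reactants: 15 (3S,4E)-7-[5-(furan-3-ylmethyl)furan-3-yl]-4-methylhepta-1,4-dien-3-ol
Product: 16 (3S,4E)-7-[5-(furan-3-ylmethyl)furan-3-yl]-4-methylhepta-1,4-dien-3-yl propanoate
Conditions: (EtCO)2O, Et3N, 4-(dimethylamino)pyridine (cat.), CH2Cl2, 0 °C
Reagents that add atoms: propanoic anhydride, CCC(=O)OC(=O)CC
Why: Nucleophile-catalysed acylation at oxygen; the C10–O bond is not touched, so the configuration is retained, and the basic medium avoids ionisation or allylic transposition of the bis-allylic ester.

Step 10
Reactants: 16 (3S,4E)-7-[5-(furan-3-ylmethyl)furan-3-yl]-4-methylhepta-1,4-dien-3-yl propanoate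
Product: 19 (2S,4E,6E)-9-[5-(furan-3-ylmethyl)furan-3-yl]-2,6-dimethylnona-4,6-dienoic acid, via silyl ketene acetal 17 (not isolated), via trimethylsilyl ester 18 (not isolated)
Conditions: LiN(iPr)2 (1.1 equiv), THF, −78 °C, 16 added slowly to the base; Me3SiCl/Et3N, −78 to 25 °C, then 40 °C; H2O–MeOH; extraction into aq. NaHCO3 and re-acidification to pH 4 with citric acid
Reagents that add atoms: none
Why: LiN(iPr)2 removes an α-hydrogen of propanoate 16 through the closed, cyclic transition state that operates in tetrahydrofuran without a polar cosolvent, and O-silylation gives the E silyl ketene acetal 17; on warming, 17 undergoes a suprafacial [3,3]-sigmatropic shift in which C7–C8 forms as C10–O breaks, and silyl ester 18 is hydrolysed to 19. The closest known reaction type is the Ireland–Claisen rearrangement of propanoates of secondary allylic and bis-allylic carbinols with 1,3-transfer of configuration. No ring is closed. The new stereocentre C7 is controlled by the carbinol centre C10 through a chair transition state in which the alkenyl substituent on C10 is equatorial and the ketene acetal methyl group is pseudo-axial; with (3S)-16 this arrangement gives (S)-C7, and the equatorial substituent makes the new C9=C10 alkene E. Three selectivities are needed: E enolisation, secured by slow addition of the ester to the base at −78 °C without polar additive; reaction through the vinyl group and not through the C11=C12 alkene, secured because the vinyl terminus C8 is an unsubstituted CH2 whereas the competing path must join two substituted carbons (both paths end in a conjugated diene, so the preference is steric); and deprotonation at the ester α-carbon in preference to the difurylmethane CH2, secured by the higher kinetic acidity of the ester and a near-stoichiometric charge of base. A Z ketene acetal would pass through the same chair to the enantiomer, so the enantiomeric purity of 19 is expected to follow the geometric purity of 17 and is to be assayed at alcohol 20.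

Step 11
Reactants: 19 (2S,4E,6E)-9-[5-(furan-3-ylmethyl)furan-3-yl]-2,6-dimethylnona-4,6-dienoic acid
Product: 20 (2S,4E,6E)-9-[5-(furan-3-ylmethyl)furan-3-yl]-2,6-dimethylnona-4,6-dien-1-ol
Conditions: LiAlH4, Et2O, 0 °C; H2O, aq. NaOH, H2O
Reagents that add atoms: none
Why: Hydride reduction of a carboxylic acid to the primary alcohol; the α-stereocentre of the carboxylate is not enolised under these conditions and the diene and furans are inert.

Step 12
Reactants: 20 (2S,4E,6E)-9-[5-(furan-3-ylmethyl)furan-3-yl]-2,6-dimethylnona-4,6-dien-1-ol
Product: 21 (2S,4E,6E)-9-[5-(furan-3-ylmethyl)furan-3-yl]-2,6-dimethylnona-4,6-dienal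
Conditions: Dess–Martin periodinane, pyridine, CH2Cl2, 0 to 25 °C; used directly
Reagents that add atoms: none
Why: Dess–Martin oxidation under buffered, non-basic conditions, which is known to keep α-methyl aldehydes configurationally intact; the furans and the diene tolerate the hypervalent iodine reagent at this temperature.

Step 13
Reactants: 22 4-hydroxy-3-methylfuran-2(5H)-one
Product: 23 4-methoxy-3-methylfuran-2(5H)-one
Conditions: (MeO)2SO2, K2CO3, acetone, reflux
Reagents that add atoms: dimethyl sulfate, COS(=O)(=O)OC
Why: O-Alkylation of the tetronate anion at the enol oxygen; the C3 methyl group blocks C-alkylation at the only nucleophilic carbon.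

Step 14
Reactants: 23 4-methoxy-3-methylfuran-2(5H)-one; 21 (2S,4E,6E)-9-[5-(furan-3-ylmethyl)furan-3-yl]-2,6-dimethylnona-4,6-dienal
Product: 25 5-{(2S,4E,6E)-9-[5-(furan-3-ylmethyl)furan-3-yl]-1-hydroxy-2,6-dimethylnona-4,6-dien-1-yl}-4-methoxy-3-methylfuran-2(5H)-one (mixture of diastereomers at ring C5 and at the carbinol carbon), via lithium furanolate 24 (not isolated)
Conditions: LiN(iPr)2, THF, −78 °C, 23; then 21, −78 °C; AcOH
Reagents that add atoms: none
Why: Aldol addition of the C5-lithiated methyl tetronate (a 2-furanolate) to the aldehyde forms the C5–C6 bond; addition at −78 °C to the preformed anion is faster than enolisation of 21, and the two new stereocentres are removed in the next step.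

Step 15
Reactants: 25 5-{(2S,4E,6E)-9-[5-(furan-3-ylmethyl)furan-3-yl]-1-hydroxy-2,6-dimethylnona-4,6-dien-1-yl}-4-methoxy-3-methylfuran-2(5H)-one
Product: 27 (5Z)-5-{(2S,4E,6E)-9-[5-(furan-3-ylmethyl)furan-3-yl]-2,6-dimethylnona-4,6-dien-1-ylidene}-4-methoxy-3-methylfuran-2(5H)-one, via mesylate 26 (not isolated)
Conditions: MeSO2Cl, Et3N, CH2Cl2, 0 °C; then DBU (1.2 equiv), 0 to 25 °C, short contact
Reagents that add atoms: none
Why: Mesylation followed by E1cB elimination through the acidic C5 hydrogen; the Z isomer is expected because in the E isomer the chain would clash with the C4 methoxy group, and all diastereomers of 25 converge on the same alkene.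

Step 16
Reactants: 27 (5Z)-5-{(2S,4E,6E)-9-[5-(furan-3-ylmethyl)furan-3-yl]-2,6-dimethylnona-4,6-dien-1-ylidene}-4-methoxy-3-methylfuran-2(5H)-one
Product: 28 (5Z)-5-{(2S,4E,6E)-9-[5-(furan-3-ylmethyl)furan-3-yl]-2,6-dimethylnona-4,6-dien-1-ylidene}-4-hydroxy-3-methylfuran-2(5H)-one
Conditions: LiCl, DMSO, 80 °C; then cold 0.5 M HCl to pH 3, extraction
Reagents that add atoms: none
Why: O-Demethylation by chloride attack at the methyl carbon of a vinylogous methyl carbonate, with the tetronate as leaving group; no base or Lewis acid is present, so C7, the alkenes and the furans should be unaffected.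

## Compound list

1 | furan-3-ylmethanol | OCc1ccoc1 | starting material
2 | 3-(bromomethyl)furan | BrCc1ccoc1 | intermediate
3 | furan-3-carbaldehyde | O=Cc1ccoc1 | starting material
4 | lithium furan-3-yl(morpholin-4-yl)methanolate | [Li]OC(N1CCOCC1)c1ccoc1 | intermediate (not isolated)
5 | lithium (5-lithiofuran-3-yl)(morpholin-4-yl)methanolate | [Li]OC(N1CCOCC1)c1coc([Li])c1 | intermediate (not isolated)
6 | lithium [5-(furan-3-ylmethyl)furan-3-yl](morpholin-4-yl)methanolate | [Li]OC(N1CCOCC1)c1coc(Cc2ccoc2)c1 | intermediate (not isolated)
7 | 5-(furan-3-ylmethyl)furan-3-carbaldehyde | O=Cc1coc(Cc2ccoc2)c1 | intermediate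
8 | methyl (2E)-3-[5-(furan-3-ylmethyl)furan-3-yl]prop-2-enoate | COC(=O)/C=C/c1coc(Cc2ccoc2)c1 | intermediate
9 | methyl 3-[5-(furan-3-ylmethyl)furan-3-yl]propanoate | COC(=O)CCc1coc(Cc2ccoc2)c1 | intermediate
10 | {3-[5-(furan-3-ylmethyl)furan-3-yl]-1-methoxypropoxy}bis(2-methylpropyl)alumane | COC(CCc1coc(Cc2ccoc2)c1)O[Al](CC(C)C)CC(C)C | intermediate (not isolated)
11 | 3-[5-(furan-3-ylmethyl)furan-3-yl]propanal | O=CCCc1coc(Cc2ccoc2)c1 | intermediate
12 | (2E)-5-[5-(furan-3-ylmethyl)furan-3-yl]-2-methylpent-2-enal | O=C/C(C)=C/CCc1coc(Cc2ccoc2)c1 | intermediate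
13 | vinylmagnesium bromide | C=C[Mg]Br | starting material
14 | rac-(4E)-7-[5-(furan-3-ylmethyl)furan-3-yl]-4-methylhepta-1,4-dien-3-ol | OC(C=C)/C(C)=C/CCc1coc(Cc2ccoc2)c1 | intermediate
15 | (3S,4E)-7-[5-(furan-3-ylmethyl)furan-3-yl]-4-methylhepta-1,4-dien-3-ol | O[C@@H](C=C)/C(C)=C/CCc1coc(Cc2ccoc2)c1 | intermediate
16 | (3S,4E)-7-[5-(furan-3-ylmethyl)furan-3-yl]-4-methylhepta-1,4-dien-3-yl propanoate | CCC(=O)O[C@@H](C=C)/C(C)=C/CCc1coc(Cc2ccoc2)c1 | intermediate
17 | {[(1E)-1-{[(3S,4E)-7-[5-(furan-3-ylmethyl)furan-3-yl]-4-methylhepta-1,4-dien-3-yl]oxy}prop-1-en-1-yl]oxy}trimethylsilane | C/C=C(/O[Si](C)(C)C)O[C@@H](C=C)/C(C)=C/CCc1coc(Cc2ccoc2)c1 | intermediate (not isolated)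
18 | trimethylsilyl (2S,4E,6E)-9-[5-(furan-3-ylmethyl)furan-3-yl]-2,6-dimethylnona-4,6-dienoate | C[Si](C)(C)OC(=O)[C@@H](C)C/C=C/C(C)=C/CCc1coc(Cc2ccoc2)c1 | intermediate (not isolated)
19 | (2S,4E,6E)-9-[5-(furan-3-ylmethyl)furan-3-yl]-2,6-dimethylnona-4,6-dienoic acid | OC(=O)[C@@H](C)C/C=C/C(C)=C/CCc1coc(Cc2ccoc2)c1 | intermediate
20 | (2S,4E,6E)-9-[5-(furan-3-ylmethyl)furan-3-yl]-2,6-dimethylnona-4,6-dien-1-ol | OC[C@@H](C)C/C=C/C(C)=C/CCc1coc(Cc2ccoc2)c1 | intermediate
21 | (2S,4E,6E)-9-[5-(furan-3-ylmethyl)furan-3-yl]-2,6-dimethylnona-4,6-dienal | O=C[C@@H](C)C/C=C/C(C)=C/CCc1coc(Cc2ccoc2)c1 | intermediate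
22 | 4-hydroxy-3-methylfuran-2(5H)-one (3-methyltetronic acid) | CC1=C(O)COC1=O | starting material
23 | 4-methoxy-3-methylfuran-2(5H)-one | CC1=C(OC)COC1=O | intermediate
24 | lithium 4-methoxy-3-methylfuran-2-olate | [Li]Oc1occ(OC)c1C | intermediate (not isolated)
25 | 5-{(2S,4E,6E)-9-[5-(furan-3-ylmethyl)furan-3-yl]-1-hydroxy-2,6-dimethylnona-4,6-dien-1-yl}-4-methoxy-3-methylfuran-2(5H)-one (diastereomer mixture) | CC1=C(OC)C(OC1=O)C(O)[C@@H](C)C/C=C/C(C)=C/CCc2coc(Cc3ccoc3)c2 | intermediate
26 | 1-(3-methoxy-4-methyl-5-oxo-2,5-dihydrofuran-2-yl)-(2S,4E,6E)-9-[5-(furan-3-ylmethyl)furan-3-yl]-2,6-dimethylnona-4,6-dien-1-yl methanesulfonate (diastereomer mixture) | CC1=C(OC)C(OC1=O)C(OS(C)(=O)=O)[C@@H](C)C/C=C/C(C)=C/CCc2coc(Cc3ccoc3)c2 | intermediate (not isolated)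
27 | (5Z)-5-{(2S,4E,6E)-9-[5-(furan-3-ylmethyl)furan-3-yl]-2,6-dimethylnona-4,6-dien-1-ylidene}-4-methoxy-3-methylfuran-2(5H)-one | CC1=C(OC)/C(=C/[C@@H](C)C/C=C/C(C)=C/CCc2coc(Cc3ccoc3)c2)OC1=O | intermediate
28 | (5Z)-5-{(2S,4E,6E)-9-[5-(furan-3-ylmethyl)furan-3-yl]-2,6-dimethylnona-4,6-dien-1-ylidene}-4-hydroxy-3-methylfuran-2(5H)-one | CC1=C(O)/C(=C/[C@@H](C)C/C=C/C(C)=C/CCc2coc(Cc3ccoc3)c2)OC1=O | target

## Step count and least certain steps

Total: 16 steps. Longest linear sequence: 15 steps (steps 1 to 12 and 14 to 16, from furan-3-ylmethanol 1); step 13 is a one-step side branch.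

**Step 10 (key step).** Three processes can fail:

- Incomplete geometric control in the enolisation. The minor ketene acetal isomer rearranges through the same chair to the enantiomer, so the loss appears as erosion of enantiomeric purity and cannot be removed by chromatography.
- Competing rearrangement through the C11=C12 alkene. This also yields a conjugated diene and is disfavoured only by the greater substitution at its bond-forming terminus.
- Deprotonation at the difurylmethane CH2 group by surplus amide base.

The fallback makes the same C7–C8 bond by auxiliary-controlled enolate alkylation, which gives separable diastereomers. It sets out from enal 12. Horner–Wadsworth–Emmons reaction with triethyl phosphonoacetate and NaH should give ethyl (2E,4E)-7-[5-(furan-3-ylmethyl)furan-3-yl]-4-methylhepta-2,4-dienoate F1. Reduction with iBu2AlH gives (2E,4E)-7-[5-(furan-3-ylmethyl)furan-3-yl]-4-methylhepta-2,4-dien-1-ol F2, and CBr4 with PPh3 gives 4-[(3E,5E)-7-bromo-4-methylhepta-3,5-dien-1-yl]-2-(furan-3-ylmethyl)furan F3. The sodium enolate of (4R)-4-benzyl-3-propanoyl-1,3-oxazolidin-2-one (NaN(SiMe3)2, THF, −78 °C) is alkylated with F3 on the face away from the benzyl group to give (4R)-4-benzyl-3-{(2S,4E,6E)-9-[5-(furan-3-ylmethyl)furan-3-yl]-2,6-dimethylnona-4,6-dienoyl}-1,3-oxazolidin-2-one F4. Reductive removal of the auxiliary with LiBH4 returns to the route at alcohol 20.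

**Step 2.** The alkylation of organolithium 5 can stall. Possible causes are halogen–lithium exchange with bromide 2, or proton transfer from the acidic CH2 group of the newly formed difurylmethane to unreacted 5. Metalation may also not be fully selective for C5. The fallback separates metalation from C–C bond formation. It sets out from aldehyde 3: the same lithiation is quenched with Bu3SnCl and hydrolysed to 5-(tributylstannyl)furan-3-carbaldehyde F5. Stille coupling of F5 with bromide 2 under Pd(PPh3)4 (zerovalent palladium) in THF returns to the route at aldehyde 7.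

**Step 8.** The acylation may be slow, or the enantiomers poorly discriminated, because the large substituent is branched next to the carbinol carbon. A resolution also discards at least half of the material. The fallback replaces resolution by asymmetric reduction. It sets out from racemate 14: oxidation with MnO2 gives (4E)-7-[5-(furan-3-ylmethyl)furan-3-yl]-4-methylhepta-1,4-dien-3-one F6. Reduction with BH3·SMe2 catalysed by (R)-1-methyl-3,3-diphenyltetrahydro-1H,3H-pyrrolo[1,2-c][1,3,2]oxazaborole (the oxazaborolidine of the Corey–Bakshi–Shibata reduction), with the α-branched alkenyl group taken as the larger substituent, is expected to deliver hydride to the face that gives the S alcohol. This returns to the route at 15.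

**Step 15.** The elimination may give incomplete Z selectivity, and prolonged contact with DBU may epimerise C7 through the extended enolate of the ylidene lactone. The fallback forms the C5=C6 alkene by olefination under weaker base. It sets out from methyl tetronate 23. Radical bromination with N-bromosuccinimide gives 5-bromo-4-methoxy-3-methylfuran-2(5H)-one F7, and PPh3 gives (3-methoxy-4-methyl-5-oxo-2,5-dihydrofuran-2-yl)triphenylphosphonium bromide F8. Et3N generates 4-methoxy-3-methyl-5-(triphenylphosphoranylidene)furan-2(5H)-one F9, whose Wittig reaction with aldehyde 21 returns to the route at 27. Any E isomer would be equilibrated with a trace of iodine.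

**Step 16.** Displacement at the methyl group may be sluggish and need prolonged heating, during which the exocyclic alkene or the diene can isomerise and the furans degrade. The fallback changes the mask to one removed by fluoride at low temperature. It sets out from tetronic acid 22. Mitsunobu alkylation with 2-(trimethylsilyl)ethanol (PPh3, diisopropyl azodicarboxylate) gives 3-methyl-4-[2-(trimethylsilyl)ethoxy]furan-2(5H)-one F10. Deprotonation with LiN(iPr)2 gives lithium 3-methyl-4-[2-(trimethylsilyl)ethoxy]furan-2-olate F11, which adds to aldehyde 21 to give 5-{(2S,4E,6E)-9-[5-(furan-3-ylmethyl)furan-3-yl]-1-hydroxy-2,6-dimethylnona-4,6-dien-1-yl}-3-methyl-4-[2-(trimethylsilyl)ethoxy]furan-2(5H)-one F12. Mesylation gives the corresponding methanesulfonate F13, and elimination with DBU gives (5Z)-5-{(2S,4E,6E)-9-[5-(furan-3-ylmethyl)furan-3-yl]-2,6-dimethylnona-4,6-dien-1-ylidene}-3-methyl-4-[2-(trimethylsilyl)ethoxy]furan-2(5H)-one F14. Bu4NF in THF at 0 °C, followed by mild acidification, returns to the route at target 28.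

## Further compounds

F1 | step 10 | ethyl (2E,4E)-7-[5-(furan-3-ylmethyl)furan-3-yl]-4-methylhepta-2,4-dienoate | CCOC(=O)/C=C/C(C)=C/CCc1coc(Cc2ccoc2)c1
F2 | step 10 | (2E,4E)-7-[5-(furan-3-ylmethyl)furan-3-yl]-4-methylhepta-2,4-dien-1-ol | OC/C=C/C(C)=C/CCc1coc(Cc2ccoc2)c1
F3 | step 10 | 4-[(3E,5E)-7-bromo-4-methylhepta-3,5-dien-1-yl]-2-(furan-3-ylmethyl)furan | BrC/C=C/C(C)=C/CCc1coc(Cc2ccoc2)c1
F4 | step 10 | (4R)-4-benzyl-3-{(2S,4E,6E)-9-[5-(furan-3-ylmethyl)furan-3-yl]-2,6-dimethylnona-4,6-dienoyl}-1,3-oxazolidin-2-one | O=C1OC[C@@H](Cc2ccccc2)N1C(=O)[C@@H](C)C/C=C/C(C)=C/CCc3coc(Cc4ccoc4)c3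
F5 | step 2 | 5-(tributylstannyl)furan-3-carbaldehyde | O=Cc1coc([Sn](CCCC)(CCCC)CCCC)c1
F6 | step 8 | (4E)-7-[5-(furan-3-ylmethyl)furan-3-yl]-4-methylhepta-1,4-dien-3-one | C=CC(=O)/C(C)=C/CCc1coc(Cc2ccoc2)c1
F7 | step 15 | 5-bromo-4-methoxy-3-methylfuran-2(5H)-one | CC1=C(OC)C(Br)OC1=O
F8 | step 15 | (3-methoxy-4-methyl-5-oxo-2,5-dihydrofuran-2-yl)triphenylphosphonium bromide | CC1=C(OC)C(OC1=O)[P+](c2ccccc2)(c2ccccc2)c2ccccc2.[Br-]
F9 | step 15 | 4-methoxy-3-methyl-5-(triphenylphosphoranylidene)furan-2(5H)-one | CC1=C(OC)C(OC1=O)=P(c2ccccc2)(c2ccccc2)c2ccccc2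
F10 | step 16 | 3-methyl-4-[2-(trimethylsilyl)ethoxy]furan-2(5H)-one | CC1=C(OCC[Si](C)(C)C)COC1=O
F11 | step 16 | lithium 3-methyl-4-[2-(trimethylsilyl)ethoxy]furan-2-olate | [Li]Oc1occ(OCC[Si](C)(C)C)c1C
F12 | step 16 | 5-{(2S,4E,6E)-9-[5-(furan-3-ylmethyl)furan-3-yl]-1-hydroxy-2,6-dimethylnona-4,6-dien-1-yl}-3-methyl-4-[2-(trimethylsilyl)ethoxy]furan-2(5H)-one | CC1=C(OCC[Si](C)(C)C)C(OC1=O)C(O)[C@@H](C)C/C=C/C(C)=C/CCc2coc(Cc3ccoc3)c2
F13 | step 16 | (2S,4E,6E)-9-[5-(furan-3-ylmethyl)furan-3-yl]-2,6-dimethyl-1-{4-methyl-5-oxo-3-[2-(trimethylsilyl)ethoxy]-2,5-dihydrofuran-2-yl}nona-4,6-dien-1-yl methanesulfonate | CC1=C(OCC[Si](C)(C)C)C(OC1=O)C(OS(C)(=O)=O)[C@@H](C)C/C=C/C(C)=C/CCc2coc(Cc3ccoc3)c2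
F14 | step 16 | (5Z)-5-{(2S,4E,6E)-9-[5-(furan-3-ylmethyl)furan-3-yl]-2,6-dimethylnona-4,6-dien-1-ylidene}-3-methyl-4-[2-(trimethylsilyl)ethoxy]furan-2(5H)-one | CC1=C(OCC[Si](C)(C)C)/C(=C/[C@@H](C)C/C=C/C(C)=C/CCc2coc(Cc3ccoc3)c2)OC1=O
A1 | alternative 1 | tert-butyl{[4-({[1-(furan-3-yl)but-3-en-2-yl]oxy}(methoxy)methyl)pent-4-en-1-yl]oxy}dimethylsilane | C=C(CCCO[Si](C)(C)C(C)(C)C)C(OC)OC(C=C)Cc1ccoc1
A2 | alternative 1 | tert-butyl{3-[5-(furan-3-ylmethyl)furan-3-yl]propoxy}dimethylsilane | CC(C)(C)[Si](C)(C)OCCCc1coc(Cc2ccoc2)c1
A3 | alternative 2 | (2E,6S,8E,10E)-13-[5-(furan-3-ylmethyl)furan-3-yl]-3-methoxy-2,6,10-trimethyltrideca-2,8,10-trien-4-ynoic acid | OC(=O)/C(C)=C(OC)\C#C[C@@H](C)C/C=C/C(C)=C/CCc1coc(Cc2ccoc2)c1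
A4 | alternative 2 | (5Z)-5-{(2S,4E,6E)-9-[5-(furan-3-ylmethyl)furan-3-yl]-2,6-dimethylnona-4,6-dien-1-ylidene}-4-methoxy-3-methylfuran-2(5H)-one | CC1=C(OC)/C(=C/[C@@H](C)C/C=C/C(C)=C/CCc2coc(Cc3ccoc3)c2)OC1=O
A5 | alternative 3 | ethyl 3-(furan-3-yl)propanoate | CCOC(=O)CCc1ccoc1
A6 | alternative 3 | ethyl 3-[5-(4,4,5,5-tetramethyl-1,3,2-dioxaborolan-2-yl)furan-3-yl]propanoate | CCOC(=O)CCc1coc(B2OC(C)(C)C(C)(C)O2)c1
A7 | alternative 3 | ethyl 3-[5-(furan-3-ylmethyl)furan-3-yl]propanoate | CCOC(=O)CCc1coc(Cc2ccoc2)c1
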